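The route rests on cutting the C1''=C2'' Z alkene next to ring B. Because O4' sits ortho to C3', and C6'' of the side chain can be held at the acid oxidation level in place of the prenyl-type alkene, O4' and C6'' are tied together as an aryl ester. Ring-closing metathesis of the resulting 4-bromo-2-vinylphenyl (R)-4-methylhex-5-enoate then forms C1''=C2'' inside a nine-membered lactone fused to ring B. This fixes the Z geometry and leaves no trisubstituted alkene for the catalyst to attack. The lactone carbonyl is later converted into the isopropylidene terminus, and the bromide carries the ring-B unit into a Suzuki coupling with a 3-iodochromone.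

Key step: step 6

Remark on the chemistry: side-chain carbons are numbered C1'' to C8'' outward from C3' of ring B, and the hydride reduction product of the lactone is formulated as the ring-opened phenol aldehyde, because a nine-membered aryl hemiacetal is not expected to persist.

Step 1
Reactants: 1 (R)-beta-citronellene, (3R)-3,7-dimethylocta-1,6-diene
Product: 2 2,2-dimethyl-3-[(3R)-3-methylpent-4-en-1-yl]oxirane (both epimers at the oxirane CH)
Conditions: mCPBA (1.05 equiv), NaHCO3, CH2Cl2, 0 °C
Reagents that add atoms: 3-chloroperoxybenzoic acid (mCPBA), O=C(OO)c1cccc(Cl)c1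
Why: Prilezhaev epoxidation strongly prefers the electron-rich trisubstituted alkene over the monosubstituted vinyl group, and the new oxirane stereocentre is irrelevant because that carbon becomes the aldehyde carbon in step 2.

Step 2
Reactants: 2 2,2-dimethyl-3-[(3R)-3-methylpent-4-en-1-yl]oxirane
Product: 4 (4R)-4-methylhex-5-enal, via vicinal diol 3 (not isolated)
Conditions: H5IO6 (1.1 equiv), THF/H2O, 0 °C to rt
Reagents that add atoms: none
Why: Acid-mediated hydrolysis of the epoxide to the glycol followed by Malaprade periodate cleavage in the same flask should excise acetone and leave the aldehyde, with the remote C4 stereocentre untouched.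

Step 3
Reactants: 4 (4R)-4-methylhex-5-enal
Product: 5 (4R)-4-methylhex-5-enoic acid
Conditions: NaClO2, NaH2PO4, 2-methyl-2-butene, t-BuOH/H2O, 0 °C to rt
Reagents that add atoms: sodium chlorite, [Na+].[O-]Cl=O
Why: Pinnick chlorite oxidation converts the aldehyde to the acid under buffered conditions, while excess 2-methyl-2-butene intercepts hypochlorous acid before it can reach the terminal vinyl group.

Step 4
Reactants: 6 5-bromosalicylaldehyde (5-bromo-2-hydroxybenzaldehyde)
Product: 7 4-bromo-2-vinylphenol
Conditions: Ph3PCH3Br (2.4 equiv), KOtBu (2.4 equiv), THF, 0 °C to rt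
Reagents that add atoms: methyltriphenylphosphonium bromide, C[P+](c1ccccc1)(c1ccccc1)c1ccccc1.[Br-]
Why: Wittig methylenation with more than two equivalents of ylide tolerates the free phenol, since the first equivalent only forms the phenoxide, and should turn the formyl group into the styrene needed for metathesis.

Step 5
Reactants: 5 (4R)-4-methylhex-5-enoic acid, 7 4-bromo-2-vinylphenol
Product: 8 4-bromo-2-vinylphenyl (4R)-4-methylhex-5-enoate
Conditions: N,N'-dicyclohexylcarbodiimide (1.2 equiv), DMAP (0.1 equiv), CH2Cl2, 0 °C to rt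
Reagents that add atoms: none
Why: Steglich esterification through the O-acylisourea and the acylpyridinium ion acylates the phenol under neutral conditions, and the stereocentre gamma to the carboxyl group cannot enolise.

Step 6
Reactants: 8 4-bromo-2-vinylphenyl (4R)-4-methylhex-5-enoate
Product: 9 (5R,6Z)-9-bromo-5-methyl-4,5-dihydro-1-benzoxonin-2(3H)-one (nine-membered lactone fused to ring B)
Conditions: (H2IMes)(PCy3)Cl2Ru=CHPh, second-generation Grubbs catalyst (10 mol%), 1,4-benzoquinone (20 mol%), toluene, 0.002 M, slow addition of 8, 80 °C, Ar sparge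
Reagents that add atoms: none
Why: Ring-closing metathesis: the ruthenium alkylidene is handed on to one terminal alkene of 8 (most readily the aliphatic vinyl group), adds intramolecularly to the other to give a ruthenacyclobutane, and cycloreversion releases ethene, whose removal by the argon stream drives the closure. The closest known reaction type is the ring-closing metathesis of ortho-alkenylaryl alkenoates to eight- to ten-membered benzo-fused lactones. The single ring formed is nine-membered and closes in the endo sense, C1'' (styrene carbon) and C2'' (hexenoate carbon) both becoming ring members, with the O4'–C4'–C3' edge of ring B and the planar ester holding the two chain ends on the same side. No stereocentre is created; C3'' is a spectator, and the quinone scavenges ruthenium hydrides that could otherwise move the alkene through that centre. The step needs Z geometry and ring closure in preference to chain growth: an E alkene cannot be accommodated in a nine-membered ring that already contains a benzene edge and an ester, so the reversible process should settle on the Z lactone, while the ortho placement of the two reacting arms, high dilution and slow addition favour cyclisation.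

Step 7
Reactants: 9 (5R,6Z)-9-bromo-5-methyl-4,5-dihydro-1-benzoxonin-2(3H)-one
Product: 10 (4R,5Z)-6-(5-bromo-2-hydroxyphenyl)-4-methylhex-5-enal
Conditions: iBu2AlH (1.1 equiv), CH2Cl2, −78 °C; then aqueous potassium sodium tartrate
Reagents that add atoms: none
Why: Partial hydride reduction of a lactone with iBu2AlH at low temperature should stop at the aluminium hemiacetal, which releases the aldehyde and the ring-B phenol only on work-up, as in the reduction of dihydrocoumarins to chromanols.

Step 8
Reactants: 10 (4R,5Z)-6-(5-bromo-2-hydroxyphenyl)-4-methylhex-5-enal, 11 isopropyltriphenylphosphonium iodide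
Product: 13 4-bromo-2-[(1Z,3R)-3,7-dimethylocta-1,6-dien-1-yl]phenol, via isopropylidenetriphenylphosphorane 12 (not isolated)
Conditions: 11 (3.0 equiv), KN(SiMe3)2 (2.9 equiv), THF, 0 °C; then 10, −78 °C to rt
Reagents that add atoms: none
Why: Wittig olefination with the non-stabilised isopropylidene ylide, used in excess because one equivalent is consumed by the phenol, installs the C6''=C7'' alkene, which has no geometry to control, and the amide base avoids bromine–metal exchange.

Step 9
Reactants: 13 4-bromo-2-[(1Z,3R)-3,7-dimethylocta-1,6-dien-1-yl]phenol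
Product: 14 tert-butyl{4-bromo-2-[(1Z,3R)-3,7-dimethylocta-1,6-dien-1-yl]phenoxy}dimethylsilane
Conditions: TBSCl (1.3 equiv), imidazole (2.5 equiv), DMF, rt
Reagents that add atoms: tert-butyldimethylsilyl chloride (TBSCl), CC(C)(C)[Si](C)(C)Cl
Why: Imidazole-promoted O-silylation masks the acidic phenol before the two palladium-catalysed steps and is removable with fluoride, which does not endanger the Z alkene.

Step 10
Reactants: 14 tert-butyl{4-bromo-2-[(1Z,3R)-3,7-dimethylocta-1,6-dien-1-yl]phenoxy}dimethylsilane
Product: 15 tert-butyl{2-[(1Z,3R)-3,7-dimethylocta-1,6-dien-1-yl]-4-(4,4,5,5-tetramethyl-1,3,2-dioxaborolan-2-yl)phenoxy}dimethylsilane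
Conditions: B2pin2 (1.2 equiv), Pd(dppf)Cl2 (5 mol%), KOAc (3 equiv), 1,4-dioxane, 85 °C
Reagents that add atoms: bis(pinacolato)diboron, CC1(C)OB(OC1(C)C)B1OC(C)(C)C(C)(C)O1
Why: Miyaura borylation (oxidative addition of zerovalent palladium to the unhindered aryl bromide, acetate-assisted transmetalation with the diboron, reductive elimination) should give the arylboronate while the silyl ether and both alkenes remain spectators.

Step 11
Reactants: 16 2',4'-dihydroxyacetophenone
Product: 17 1-[2-hydroxy-4-(triisopropylsilyloxy)phenyl]ethanone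
Conditions: TIPSCl (1.05 equiv), imidazole (2.2 equiv), CH2Cl2, 0 °C to rt
Reagents that add atoms: triisopropylsilyl chloride, CC(C)[Si](Cl)(C(C)C)C(C)C
Why: Silylation should be selective for the 4-OH because the 2-OH is hydrogen-bonded to the acetyl carbonyl and more hindered, a standard regioselective protection of this acetophenone.

Step 12
Reactants: 17 1-[2-hydroxy-4-(triisopropylsilyloxy)phenyl]ethanone
Product: 19 3-iodo-7-(triisopropylsilyloxy)-4H-chromen-4-one, via enaminone 18 (not isolated)
Conditions: Me2NCH(OMe)2 (2 equiv), toluene, 90 °C; evaporate; then I2 (1.5 equiv), pyridine (1.5 equiv), CHCl3, rt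
Reagents that add atoms: N,N-dimethylformamide dimethyl acetal, COC(OC)N(C)C; iodine, [I][I]
Why: Condensation of the methyl ketone with the formamide acetal gives the enaminone, whose electrophilic alpha-iodination is followed by attack of the chelated phenol on the iminium carbon and loss of dimethylamine, the standard enaminone iodocyclisation route to 3-iodochromones.

Step 13
Reactants: 15 tert-butyl{2-[(1Z,3R)-3,7-dimethylocta-1,6-dien-1-yl]-4-(4,4,5,5-tetramethyl-1,3,2-dioxaborolan-2-yl)phenoxy}dimethylsilane, 19 3-iodo-7-(triisopropylsilyloxy)-4H-chromen-4-one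
Product: 20 3-{4-(tert-butyldimethylsilyloxy)-3-[(1Z,3R)-3,7-dimethylocta-1,6-dien-1-yl]phenyl}-7-(triisopropylsilyloxy)-4H-chromen-4-one
Conditions: 19 (1.2 equiv), Pd(dppf)Cl2 (5 mol%), Na2CO3 (aq, 3 equiv), DME, 65 °C
Reagents that add atoms: none
Why: Suzuki–Miyaura coupling: the 3-iodochromone is an activated alkenyl iodide that undergoes fast oxidative addition, and carbonate-mediated transmetalation of the arylboronate should forge the C3–C1' bond under conditions mild enough for the chromone ring and both silyl ethers.

Step 14
Reactants: 20 3-{4-(tert-butyldimethylsilyloxy)-3-[(1Z,3R)-3,7-dimethylocta-1,6-dien-1-yl]phenyl}-7-(triisopropylsilyloxy)-4H-chromen-4-one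
Product: 21 3-{3-[(1Z,3R)-3,7-dimethylocta-1,6-dien-1-yl]-4-hydroxyphenyl}-7-hydroxy-4H-chromen-4-one (CNP0200226.1)
Conditions: Bu4NF (2.5 equiv), AcOH (2.5 equiv), THF, 0 °C to rt
Reagents that add atoms: none
Why: Fluoride-mediated desilylation through pentacoordinate silicon cleaves both aryl silyl ethers, and the acetic acid buffer keeps the medium from opening the chromone ring or disturbing the Z alkene.

Compound list
1 | (R)-beta-citronellene, (3R)-3,7-dimethylocta-1,6-diene | CC(C)=CCC[C@@H](C)C=C | starting material
2 | 2,2-dimethyl-3-[(3R)-3-methylpent-4-en-1-yl]oxirane (epimers at the oxirane CH) | CC1(C)OC1CC[C@@H](C)C=C | intermediate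
3 | (6R)-2,6-dimethyloct-7-ene-2,3-diol (epimers at C3; not isolated) | CC(C)(O)C(O)CC[C@@H](C)C=C | intermediate
4 | (4R)-4-methylhex-5-enal | O=CCC[C@@H](C)C=C | intermediate
5 | (4R)-4-methylhex-5-enoic acid | OC(=O)CC[C@@H](C)C=C | intermediate
6 | 5-bromosalicylaldehyde | O=Cc1cc(Br)ccc1O | starting material
7 | 4-bromo-2-vinylphenol | C=Cc1cc(Br)ccc1O | intermediate
8 | 4-bromo-2-vinylphenyl (4R)-4-methylhex-5-enoate | O=C(CC[C@@H](C)C=C)Oc1ccc(Br)cc1C=C | intermediate
9 | (5R,6Z)-9-bromo-5-methyl-4,5-dihydro-1-benzoxonin-2(3H)-one | O=C1CC[C@@H](C)/C=C\c2cc(Br)ccc2O1 | intermediate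
10 | (4R,5Z)-6-(5-bromo-2-hydroxyphenyl)-4-methylhex-5-enal | O=CCC[C@@H](C)/C=C\c1cc(Br)ccc1O | intermediate
11 | isopropyltriphenylphosphonium iodide | CC(C)[P+](c1ccccc1)(c1ccccc1)c1ccccc1.[I-] | starting material
12 | isopropylidenetriphenylphosphorane (not isolated) | CC(C)=P(c1ccccc1)(c1ccccc1)c1ccccc1 | intermediate
13 | 4-bromo-2-[(1Z,3R)-3,7-dimethylocta-1,6-dien-1-yl]phenol | CC(C)=CCC[C@@H](C)/C=C\c1cc(Br)ccc1O | intermediate
14 | tert-butyl{4-bromo-2-[(1Z,3R)-3,7-dimethylocta-1,6-dien-1-yl]phenoxy}dimethylsilane | CC(C)=CCC[C@@H](C)/C=C\c1cc(Br)ccc1O[Si](C)(C)C(C)(C)C | intermediate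
15 | tert-butyl{2-[(1Z,3R)-3,7-dimethylocta-1,6-dien-1-yl]-4-(4,4,5,5-tetramethyl-1,3,2-dioxaborolan-2-yl)phenoxy}dimethylsilane | CC(C)=CCC[C@@H](C)/C=C\c1cc(B2OC(C)(C)C(C)(C)O2)ccc1O[Si](C)(C)C(C)(C)C | intermediate
16 | 2',4'-dihydroxyacetophenone | CC(=O)c1ccc(O)cc1O | starting material
17 | 1-[2-hydroxy-4-(triisopropylsilyloxy)phenyl]ethanone | CC(=O)c1ccc(O[Si](C(C)C)(C(C)C)C(C)C)cc1O | intermediate
18 | (E)-3-(dimethylamino)-1-[2-hydroxy-4-(triisopropylsilyloxy)phenyl]prop-2-en-1-one (not isolated) | CN(C)/C=C/C(=O)c1ccc(O[Si](C(C)C)(C(C)C)C(C)C)cc1O | intermediate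
19 | 3-iodo-7-(triisopropylsilyloxy)-4H-chromen-4-one | O=c1c(I)coc2cc(O[Si](C(C)C)(C(C)C)C(C)C)ccc12 | intermediate
20 | 3-{4-(tert-butyldimethylsilyloxy)-3-[(1Z,3R)-3,7-dimethylocta-1,6-dien-1-yl]phenyl}-7-(triisopropylsilyloxy)-4H-chromen-4-one | CC(C)=CCC[C@@H](C)/C=C\c1cc(-c2coc3cc(O[Si](C(C)C)(C(C)C)C(C)C)ccc3c2=O)ccc1O[Si](C)(C)C(C)(C)C | intermediate
21 | 3-{3-[(1Z,3R)-3,7-dimethylocta-1,6-dien-1-yl]-4-hydroxyphenyl}-7-hydroxy-4H-chromen-4-one | CC(C)=CCC[C@@H](C)/C=C\c1cc(-c2coc3cc(O)ccc3c2=O)ccc1O | target

Total step count: 14. Longest linear sequence: 11 steps (steps 1, 2, 3, 5, 6, 7, 8, 9, 10, 13, 14).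

Steps most likely to fail

1. Step 6, ring-closing metathesis. The risk is chain growth by intermolecular metathesis outrunning closure of the strained medium ring, or hydride-mediated alkene migration eroding C3''. The fallback forms C1''=C2'' intermolecularly and corrects its geometry afterwards, setting out from 7 and 4 and returning at 14. Silylation of 7 (TBSCl, imidazole, DMF) would give tert-butyl(4-bromo-2-vinylphenoxy)dimethylsilane F1. Cross-metathesis of F1 with excess aldehyde 4, using (H2IMes)(PCy3)Cl2Ru=CHPh (second-generation Grubbs catalyst) in CH2Cl2 at 40 °C, should give (4R,5E)-6-[5-bromo-2-(tert-butyldimethylsilyloxy)phenyl]-4-methylhex-5-enal F2; no trisubstituted alkene is present at this stage. Wittig reaction of F2 with ylide 12 would give tert-butyl{4-bromo-2-[(1E,3R)-3,7-dimethylocta-1,6-dien-1-yl]phenoxy}dimethylsilane F3. Contra-thermodynamic E-to-Z isomerisation of the styrene by triplet energy transfer (fac-Ir(ppy)3, blue light, MeCN, rt) should then enrich 14, because the ortho silyloxy group and the allylic branch twist the Z isomer out of conjugation so that it is no longer sensitised. Residual F3 would be separated and resubmitted, and the route continues at step 10.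

2. Step 7, partial reduction of the aryl lactone. The risk is over-reduction: the aluminium hemiacetal may collapse by loss of the aryloxide and take up a second hydride. The fallback parks the acyl carbon as a Weinreb amide, setting out from 9 and returning at 10. Treatment of 9 with MeNH(OMe)·HCl and i-PrMgCl in THF at −20 °C should open the activated aryl ester to (4R,5Z)-6-(5-bromo-2-hydroxyphenyl)-N-methoxy-N,4-dimethylhex-5-enamide F4. Reduction of F4 with iBu2AlH (2.2 equiv, one consumed by the phenol) in THF at −78 °C stops at the chelated tetrahedral intermediate and should release aldehyde 10 on work-up.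

3. Step 13, Suzuki coupling. The risk is protodeboronation of the electron-rich boronate, or base-induced opening of the chromone ring and premature silyl loss in the aqueous carbonate medium. The fallback is a base-free Negishi coupling, setting out from 14 (step 10 is then omitted) and returning at 20. Bromine–lithium exchange on 14 (n-BuLi, THF, −78 °C) would give {4-(tert-butyldimethylsilyloxy)-3-[(1Z,3R)-3,7-dimethylocta-1,6-dien-1-yl]phenyl}lithium F5. Transmetalation with ZnCl2 gives {4-(tert-butyldimethylsilyloxy)-3-[(1Z,3R)-3,7-dimethylocta-1,6-dien-1-yl]phenyl}zinc chloride F6. Coupling of F6 with 19 under Pd(PPh3)4 in THF at rt to 50 °C should give 20.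

Further compounds
F1 | step 6 | tert-butyl(4-bromo-2-vinylphenoxy)dimethylsilane | C=Cc1cc(Br)ccc1O[Si](C)(C)C(C)(C)C
F2 | step 6 | (4R,5E)-6-[5-bromo-2-(tert-butyldimethylsilyloxy)phenyl]-4-methylhex-5-enal | O=CCC[C@@H](C)/C=C/c1cc(Br)ccc1O[Si](C)(C)C(C)(C)C
F3 | step 6 | tert-butyl{4-bromo-2-[(1E,3R)-3,7-dimethylocta-1,6-dien-1-yl]phenoxy}dimethylsilane | CC(C)=CCC[C@@H](C)/C=C/c1cc(Br)ccc1O[Si](C)(C)C(C)(C)C
F4 | step 7 | (4R,5Z)-6-(5-bromo-2-hydroxyphenyl)-N-methoxy-N,4-dimethylhex-5-enamide | CON(C)C(=O)CC[C@@H](C)/C=C\c1cc(Br)ccc1O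
F5 | step 13 | {4-(tert-butyldimethylsilyloxy)-3-[(1Z,3R)-3,7-dimethylocta-1,6-dien-1-yl]phenyl}lithium | CC(C)=CCC[C@@H](C)/C=C\c1cc([Li])ccc1O[Si](C)(C)C(C)(C)C
F6 | step 13 | {4-(tert-butyldimethylsilyloxy)-3-[(1Z,3R)-3,7-dimethylocta-1,6-dien-1-yl]phenyl}zinc chloride | CC(C)=CCC[C@@H](C)/C=C\c1cc([Zn]Cl)ccc1O[Si](C)(C)C(C)(C)C
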